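The synthesis rests on cutting the C2–C3 bond of the acyclic core. C2 is a CH flanked by the benzylic carbinol C1 (on ring A) and the acyloxymethyl carbon C3. C1–C2–C3 is therefore a 1,3-dioxygenated branch, the retron of an aldol with formaldehyde. Amine-catalysed α-hydroxymethylation of the unbranched (E)-5-(3,4-dimethoxyphenyl)pent-4-enal, with styrene ring B as a spectator, forms C2–C3 and sets C2 (R) in one operation. No ring is closed. The aldehyde carbon then takes up ring A and becomes C1, whose S configuration is relayed from C2 by chelate-controlled ketone reduction. A Z-configured acid made from a Z vinyl iodide completes the ester.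

Key step: step 4

Remark on the chemistry: the acyl unit is a C5 acid with CH3 and the carboxyl carbon cis (Z, angelate-like), so it is assembled from a Z-2-iodobutenyl unit and CO; commercial crotonaldehyde is taken as its E isomer.

Step 1
Reactants: 1 veratraldehyde (3,4-dimethoxybenzaldehyde); 2 vinylmagnesium bromide
Product: 3 (±)-1-(3,4-dimethoxyphenyl)prop-2-en-1-ol
Conditions: 2 (1.2 equiv, THF solution), THF, 0 °C; sat. aq NH4Cl
Reagents that add atoms: none
Why: Grignard 1,2-addition to a non-enolisable aromatic aldehyde; the carbinol centre forms racemic, which does not matter because it becomes sp2 in step 2.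

Step 2
Reactants: 3 (±)-1-(3,4-dimethoxyphenyl)prop-2-en-1-ol; 4 triethyl orthoacetate
Product: 6 ethyl (E)-5-(3,4-dimethoxyphenyl)pent-4-enoate, via ketene acetal 5 (not isolated)
Conditions: 4 (6 equiv), EtCO2H (5 mol%), 138 °C, EtOH distilled off
Reagents that add atoms: none
Why: Johnson–Claisen (orthoester Claisen) rearrangement: acid-catalysed exchange and loss of ethanol give ketene acetal 5, whose chair-like [3,3] shift with ring B equatorial moves the double bond into conjugation, should give the E styrene and deletes the racemic carbinol centre.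

Step 3
Reactants: 6 ethyl (E)-5-(3,4-dimethoxyphenyl)pent-4-enoate
Product: 7 (E)-5-(3,4-dimethoxyphenyl)pent-4-enal
Conditions: iBu2AlH (1.05 equiv), toluene, −78 °C; aq potassium sodium tartrate (KNaC4H4O6)
Reagents that add atoms: none
Why: Partial ester reduction with iBu2AlH: the tetrahedral aluminium hemiacetal persists at −78 °C and collapses to the aldehyde only on aqueous work-up, while the styrene and the aryl ethers do not react.

Step 4
Reactants: 7 (E)-5-(3,4-dimethoxyphenyl)pent-4-enal; 8 formaldehyde (37% aqueous solution)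
Product: 10 (R,E)-5-(3,4-dimethoxyphenyl)-2-(hydroxymethyl)pent-4-enal, via enamine 9 (not isolated)
Conditions: (S)-2-[diphenyl(trimethylsilyloxy)methyl]pyrrolidine (20 mol%), 8 (3 equiv), KH2PO4/K2HPO4 buffer pH 7, toluene, 20 °C; cold water washes to remove 8, toluene layer dried (Na2SO4) and used at once
Reagents that add atoms: none
Why: Aldehyde 7 condenses with the pyrrolidine nitrogen to the E, s-trans enamine 9, its β-carbon (the future C2) attacks formaldehyde 8, and hydrolysis of the resulting iminium ion releases 10 and the amine. This is an enamine-catalysed cross-aldol reaction, namely the known enantioselective α-hydroxymethylation of unbranched aldehydes with aqueous formaldehyde under diarylprolinol silyl ether catalysis. No ring is closed and C2–C3 is the only skeletal bond formed. C2 is the only new stereocentre and is controlled by the catalyst alone: the CPh2(OSiMe3) group of the S amine screens one face of 9, formaldehyde approaches the open face, and with the ranking CHO > CH2OH > CH2CH=CH this approach corresponds to R, the sense expected generally for electrophiles with this amine. The step needs enantiofacial selectivity, supplied by the catalyst because 7 is achiral, and cross- over self-aldol selectivity, secured by the excess and much higher electrophilicity of 8, by its lack of α-hydrogens and by the inertness of the remote styrene (ring B). The α-branched product re-forms an enamine with the bulky amine only reluctantly and the pH 7 buffer suppresses dehydration, so C2 should hold as long as 10 is carried on as its dried solution without chromatography.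

Step 5
Reactants: 10 (R,E)-5-(3,4-dimethoxyphenyl)-2-(hydroxymethyl)pent-4-enal; 11 4-bromo-1,2-dimethoxybenzene
Product: 13 (2R)-1-(3,4-dimethoxyphenyl)-2-[(E)-3-(3,4-dimethoxyphenyl)prop-2-enyl]propane-1,3-diol (both C1 epimers), via aryl Grignard reagent 12 (not isolated)
Conditions: 11 (3.3 equiv), Mg turnings (3.6 equiv), THF, 40 °C, gives 12; toluene solution of 10 added to 12 at −78 °C, then to −20 °C; sat. aq NH4Cl
Reagents that add atoms: none
Why: Grignard 1,2-addition: the first equivalent of 12 turns the C3 hydroxyl (and any hemiacetal oligomer) into its magnesium alkoxide and the second adds to the aldehyde, which at −78 °C under inverse addition should outrun enolisation and retro-aldol cleavage; C2 is untouched and the configuration created at C1 is of no consequence because step 6 erases it.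

Step 6
Reactants: 13 (2R)-1-(3,4-dimethoxyphenyl)-2-[(E)-3-(3,4-dimethoxyphenyl)prop-2-enyl]propane-1,3-diol (both C1 epimers)
Product: 14 (2R,4E)-1,5-bis(3,4-dimethoxyphenyl)-2-(hydroxymethyl)pent-4-en-1-one
Conditions: activated MnO2 (15 equiv), CH2Cl2, 20 °C; filtration through Celite
Reagents that add atoms: none
Why: Chemoselective MnO2 oxidation of a benzylic alcohol: only the carbinol activated by electron-rich ring A is dehydrogenated on the oxide surface, the saturated primary C3 hydroxyl and the styrene are left alone, both C1 epimers converge on one ketone, and the neutral heterogeneous medium should spare the enolisable C2 centre.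

Step 7
Reactants: 14 (2R,4E)-1,5-bis(3,4-dimethoxyphenyl)-2-(hydroxymethyl)pent-4-en-1-one
Product: 15 (1S,2R)-1-(3,4-dimethoxyphenyl)-2-[(E)-3-(3,4-dimethoxyphenyl)prop-2-enyl]propane-1,3-diol (syn: C1–OH and the cinnamyl arm on the same side of the zigzag ring A–C1–C2–C3)
Conditions: Zn(BH4)2 (1.5 equiv, made beforehand from ZnCl2 and NaBH4 in Et2O), Et2O/CH2Cl2, −30 → 0 °C; H2O
Reagents that add atoms: none
Why: Chelation-controlled ketone reduction with Zn(BH4)2: zinc binds the C3 oxygen and the carbonyl oxygen in a six-membered chelate in which the cinnamyl arm on C2 turns pseudoaxial to avoid ring A, so hydride is delivered to the opposite carbonyl face and C1 should emerge S, that is syn to C2 (ring A and the cinnamyl arm cis on the chelate ring).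

Step 8
Reactants: 16 (E)-crotonaldehyde
Product: 17 (Z)-2-iodobut-2-enal (I and CH3 cis)
Conditions: I2 (1.5 equiv), K2CO3 (1.2 equiv), 4-(dimethylamino)pyridine (20 mol%), THF/H2O, 20 °C
Reagents that add atoms: iodine, II
Why: Baylis–Hillman-type α-iodination: the pyridine adds in conjugate fashion, the enolate is iodinated at Cα and loss of the pyridine restores the enal as the more stable isomer with CH3 anti to CHO (Z), the geometry that later places the carboxyl carbon cis to CH3.

Step 9
Reactants: 17 (Z)-2-iodobut-2-enal
Product: 18 (Z)-2-iodobut-2-en-1-ol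
Conditions: NaBH4, MeOH, 0 °C
Reagents that add atoms: none
Why: Borohydride 1,2-reduction of an enal, which leaves the C–I bond and the double-bond geometry untouched.

Step 10
Reactants: 18 (Z)-2-iodobut-2-en-1-ol
Product: 19 tert-butyl{[(Z)-2-iodobut-2-en-1-yl]oxy}dimethylsilane
Conditions: TBSCl (1.1 equiv), imidazole (1.5 equiv), CH2Cl2, 0 → 20 °C
Reagents that add atoms: tert-butyldimethylsilyl chloride, CC(C)(C)[Si](C)(C)Cl
Why: Imidazole-promoted silylation of a primary allylic alcohol, which masks the hydroxyl so that the later acid cannot esterify itself.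

Step 11
Reactants: 19 tert-butyl{[(Z)-2-iodobut-2-en-1-yl]oxy}dimethylsilane
Product: 20 (Z)-2-{[(tert-butyldimethylsilyl)oxy]methyl}but-2-enoic acid
Conditions: Pd(OAc)2 (5 mol%), PPh3 (15 mol%), CO (1 atm), Et3N (3 equiv), DMF/H2O 9:1, 50 °C; work-up at pH 4–5 (aq NaH2PO4)
Reagents that add atoms: carbon monoxide, [C-]#[O+]; water, O
Why: Heck-type carbonylation (hydroxycarbonylation) of a vinyl iodide: oxidative addition of the C–I bond to zerovalent palladium and CO insertion both proceed with retention, so hydrolysis of the acyl-palladium species should give the acid with CH3 cis to CO2H, and the silyl ether tolerates the mild base.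

Step 12
Reactants: 15 (1S,2R)-1-(3,4-dimethoxyphenyl)-2-[(E)-3-(3,4-dimethoxyphenyl)prop-2-enyl]propane-1,3-diol; 20 (Z)-2-{[(tert-butyldimethylsilyl)oxy]methyl}but-2-enoic acid
Product: 22 (2R,4E)-5-(3,4-dimethoxyphenyl)-2-[(S)-(3,4-dimethoxyphenyl)(hydroxy)methyl]pent-4-en-1-yl (Z)-2-{[(tert-butyldimethylsilyl)oxy]methyl}but-2-enoate, via mixed anhydride 21 (not isolated)
Conditions: 20 (1.05 equiv), 2,4,6-Cl3C6H2COCl (1.05 equiv), Et3N (2.5 equiv), toluene, 20 °C, gives 21; then 15 (1.0 equiv), toluene, 70 °C
Reagents that add atoms: none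
Why: Yamaguchi-type mixed-anhydride esterification run without a nucleophilic pyridine catalyst, the variant used for angelate-type Z acids because no reversible conjugate addition can scramble the double bond; the unhindered primary C3 hydroxyl should react well ahead of the flanked secondary benzylic C1 hydroxyl, and excess Et3N neutralises the released acid.

Step 13
Reactants: 22 (2R,4E)-5-(3,4-dimethoxyphenyl)-2-[(S)-(3,4-dimethoxyphenyl)(hydroxy)methyl]pent-4-en-1-yl (Z)-2-{[(tert-butyldimethylsilyl)oxy]methyl}but-2-enoate
Product: 23 (2R,4E)-5-(3,4-dimethoxyphenyl)-2-[(S)-(3,4-dimethoxyphenyl)(hydroxy)methyl]pent-4-en-1-yl (Z)-2-(hydroxymethyl)but-2-enoate (CNP0417076.1)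
Conditions: HF·pyridine, excess pyridine, THF, 0 → 20 °C; aq NaHCO3
Reagents that add atoms: none
Why: Fluoride-driven silyl ether cleavage: pyridine-buffered HF is neither acidic enough to ionise the electron-rich benzylic C1 alcohol nor basic enough to provoke acyl migration from the C3 oxygen to the C1 oxygen or Z to E isomerisation, so only the allylic hydroxyl is unveiled.

Compound list
1 | veratraldehyde (3,4-dimethoxybenzaldehyde) | COc1ccc(C=O)cc1OC | starting material
2 | vinylmagnesium bromide | C=C[Mg]Br | starting material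
3 | (±)-1-(3,4-dimethoxyphenyl)prop-2-en-1-ol | C=CC(O)c1ccc(OC)c(OC)c1 | intermediate
4 | triethyl orthoacetate | CCOC(C)(OCC)OCC | starting material
5 | ketene acetal, 4-{1-[(1-ethoxyethenyl)oxy]prop-2-enyl}-1,2-dimethoxybenzene | C=C(OCC)OC(C=C)c1ccc(OC)c(OC)c1 | intermediate
6 | ethyl (E)-5-(3,4-dimethoxyphenyl)pent-4-enoate | CCOC(=O)CC/C=C/c1ccc(OC)c(OC)c1 | intermediate
7 | (E)-5-(3,4-dimethoxyphenyl)pent-4-enal | O=CCC/C=C/c1ccc(OC)c(OC)c1 | intermediate
8 | formaldehyde | C=O | starting material
9 | E enamine of 7 with (S)-2-[diphenyl(trimethylsilyloxy)methyl]pyrrolidine | C[Si](C)(C)OC(c1ccccc1)(c1ccccc1)[C@@H]1CCCN1/C=C/C/C=C/c1ccc(OC)c(OC)c1 | intermediate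
10 | (R,E)-5-(3,4-dimethoxyphenyl)-2-(hydroxymethyl)pent-4-enal | OC[C@@H](C/C=C/c1ccc(OC)c(OC)c1)C=O | intermediate
11 | 4-bromo-1,2-dimethoxybenzene | COc1ccc(Br)cc1OC | starting material
12 | (3,4-dimethoxyphenyl)magnesium bromide | COc1ccc([Mg]Br)cc1OC | intermediate
13 | (2R)-1-(3,4-dimethoxyphenyl)-2-[(E)-3-(3,4-dimethoxyphenyl)prop-2-enyl]propane-1,3-diol, both C1 epimers | OC[C@@H](C/C=C/c1ccc(OC)c(OC)c1)C(O)c1ccc(OC)c(OC)c1 | intermediate
14 | (2R,4E)-1,5-bis(3,4-dimethoxyphenyl)-2-(hydroxymethyl)pent-4-en-1-one | OC[C@@H](C/C=C/c1ccc(OC)c(OC)c1)C(=O)c1ccc(OC)c(OC)c1 | intermediate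
15 | (1S,2R)-1-(3,4-dimethoxyphenyl)-2-[(E)-3-(3,4-dimethoxyphenyl)prop-2-enyl]propane-1,3-diol | OC[C@@H](C/C=C/c1ccc(OC)c(OC)c1)[C@H](O)c1ccc(OC)c(OC)c1 | intermediate
16 | (E)-crotonaldehyde | C/C=C/C=O | starting material
17 | (Z)-2-iodobut-2-enal | C/C=C(\I)C=O | intermediate
18 | (Z)-2-iodobut-2-en-1-ol | C/C=C(\I)CO | intermediate
19 | tert-butyl{[(Z)-2-iodobut-2-en-1-yl]oxy}dimethylsilane | C/C=C(\I)CO[Si](C)(C)C(C)(C)C | intermediate
20 | (Z)-2-{[(tert-butyldimethylsilyl)oxy]methyl}but-2-enoic acid | C/C=C(/CO[Si](C)(C)C(C)(C)C)C(=O)O | intermediate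
21 | (Z)-2-{[(tert-butyldimethylsilyl)oxy]methyl}but-2-enoic 2,4,6-trichlorobenzoic anhydride | C/C=C(/CO[Si](C)(C)C(C)(C)C)C(=O)OC(=O)c1c(Cl)cc(Cl)cc1Cl | intermediate
22 | (2R,4E)-5-(3,4-dimethoxyphenyl)-2-[(S)-(3,4-dimethoxyphenyl)(hydroxy)methyl]pent-4-en-1-yl (Z)-2-{[(tert-butyldimethylsilyl)oxy]methyl}but-2-enoate | C/C=C(/CO[Si](C)(C)C(C)(C)C)C(=O)OC[C@@H](C/C=C/c1ccc(OC)c(OC)c1)[C@H](O)c1ccc(OC)c(OC)c1 | intermediate
23 | (2R,4E)-5-(3,4-dimethoxyphenyl)-2-[(S)-(3,4-dimethoxyphenyl)(hydroxy)methyl]pent-4-en-1-yl (Z)-2-(hydroxymethyl)but-2-enoate | C/C=C(/CO)C(=O)OC[C@@H](C/C=C/c1ccc(OC)c(OC)c1)[C@H](O)c1ccc(OC)c(OC)c1 | target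

Total step count: 13. Longest linear sequence: 9 steps (steps 1–7, 12 and 13); the acid branch (steps 8–11) is made in parallel.

Steps most likely to fail

Step 4. Turnover in the two-phase medium may be slow, and 7 may self-aldolise. The aldol may also dehydrate, and the C2 configuration may erode by enolisation during work-up. The fallback sets out from ester 6 and comes back at diol 15. It forms the C1–C2 bond by an auxiliary-controlled aldol, and C3 then stems from the ester carbon.
- Saponification of 6 (LiOH, THF/H2O) would give (E)-5-(3,4-dimethoxyphenyl)pent-4-enoic acid F1.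
- Activation with pivaloyl chloride/Et3N and N-acylation of (S)-4-benzyloxazolidin-2-one in the presence of LiCl would give (S)-4-benzyl-3-[(E)-5-(3,4-dimethoxyphenyl)pent-4-enoyl]oxazolidin-2-one F2.
- Enolisation with Bu2BOTf/iPr2NEt and Evans syn aldol addition to veratraldehyde 1 (CH2Cl2, −78 → 0 °C, buffered H2O2 work-up) should give (4S)-4-benzyl-3-{(2S,4E)-5-(3,4-dimethoxyphenyl)-2-[(S)-(3,4-dimethoxyphenyl)(hydroxy)methyl]pent-4-enoyl}oxazolidin-2-one F3. Both centres are set by the auxiliary through the closed boron transition state.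
- Reductive removal of the auxiliary with LiBH4 (Et2O, one equivalent of H2O, 0 °C) delivers 15.

Step 5. Formaldehyde may be lost by retro-aldol cleavage and C2 may epimerise at the magnesium alkoxide stage. The hemiacetal oligomers of the hydroxy aldehyde may also crack incompletely. The fallback sets out from 10 and comes back at ketone 14, so that step 6 is no longer needed. It replaces the epimerisable aldehyde as the electrophile by an amide.
- Pinnick oxidation of the crude solution of 10 (NaClO2, NaH2PO4, 2-methylbut-2-ene, t-BuOH/H2O, 0 °C) would give the configurationally robust (R,E)-5-(3,4-dimethoxyphenyl)-2-(hydroxymethyl)pent-4-enoic acid F4.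
- Carbodiimide coupling with MeONHMe·HCl and N-methylmorpholine in CH2Cl2 would give (R,E)-5-(3,4-dimethoxyphenyl)-2-(hydroxymethyl)-N-methoxy-N-methylpent-4-enamide F5.
- Weinreb ketone synthesis with excess 12 (THF, −20 → 0 °C) keeps the carbonyl masked as its magnesium chelate until the quench and should release 14.

Step 12. The activated acyl unit may isomerise from Z to E on heating, and the benzylic C1 hydroxyl may compete in the acylation. The fallback sets out from vinyl iodide 19 and diol 15 and comes back at 22, which makes step 11 unnecessary. It makes no compound outside the list (F0). The ester would be formed by palladium-catalysed alkoxycarbonylation (19 in slight excess, Pd(PPh3)4, CO 1 atm, Et3N, DMF, 60 °C). The acyl-palladium species arises from the Z iodide with retention and is intercepted by the less hindered primary hydroxyl. No free activated acid ever exists, so the geometry cannot be scrambled through one.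

Further compounds
F1 | step 4 | (E)-5-(3,4-dimethoxyphenyl)pent-4-enoic acid | OC(=O)CC/C=C/c1ccc(OC)c(OC)c1
F2 | step 4 | (S)-4-benzyl-3-[(E)-5-(3,4-dimethoxyphenyl)pent-4-enoyl]oxazolidin-2-one | O=C(CC/C=C/c1ccc(OC)c(OC)c1)N1[C@@H](Cc2ccccc2)COC1=O
F3 | step 4 | (4S)-4-benzyl-3-{(2S,4E)-5-(3,4-dimethoxyphenyl)-2-[(S)-(3,4-dimethoxyphenyl)(hydroxy)methyl]pent-4-enoyl}oxazolidin-2-one | O=C(N1[C@@H](Cc2ccccc2)COC1=O)[C@@H](C/C=C/c1ccc(OC)c(OC)c1)[C@H](O)c1ccc(OC)c(OC)c1
F4 | step 5 | (R,E)-5-(3,4-dimethoxyphenyl)-2-(hydroxymethyl)pent-4-enoic acid | OC[C@@H](C/C=C/c1ccc(OC)c(OC)c1)C(=O)O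
F5 | step 5 | (R,E)-5-(3,4-dimethoxyphenyl)-2-(hydroxymethyl)-N-methoxy-N-methylpent-4-enamide | OC[C@@H](C/C=C/c1ccc(OC)c(OC)c1)C(=O)N(C)OC
F0 | step 12 | none | none
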